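**Plan**

Retrosynthesis: a helper ester is first added at C3 (it leaves by decarboxylation in the forward sense). The C2–C3 bond of ring C (O1–C2–C3–C4–C4a–C8a) is then cut as a double C–H disconnection, which opens the flavanone to the 4-methoxybenzyl (PMB) ether of a 2-hydroxyaroylacetate. C3–C4, O1–CH2 and the ring A substituents are cut last.
Forward: rings A and B are bought as 3,4,5-trimethoxyphenol and PMBCl. Ring A is filled to hexasubstitution (steps 1–3), C2 with ring B is hung on O1 (step 4), C3 comes with tert-butyl acetate (steps 5–6), ring C closes last (step 7), and the helper leaves (step 8).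
Enabling feature: C2 stands between O1 and ring B, whose 4'-methoxy group is para to it, so at the CH2 level C2 is simply the methylene of a PMB ether, an excellent hydride donor towards DDQ. C3 is alpha to the C4 carbonyl and, with the ester, becomes a chelating soft nucleophile, so two C–H carbons are joined oxidatively.
Stereochemistry: C2, the only stereocenter of the target, is created in the ring closure under Cu(OTf)2/tBu-box control. C3 is transient. The last step is run without base so that ring C cannot open by a retro-oxa-Michael reaction.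

Key step: step 7

Assumption: the enantiomer of Cu(OTf)2/tBu-box that favours the 2S series is used in step 7. Both enantiomers of the ligand are equally available.

**Route**

Step 1
Reactants: 1 3,4,5-trimethoxyphenol
Product: 2 2-hydroxy-4,5,6-trimethoxybenzaldehyde
Conditions: MgCl2, Et3N, (CH2O)n, MeCN, reflux; then 1 M HCl
Reagents that add atoms: paraformaldehyde, written as formaldehyde, C=O
Why: Casnati–Skattebøl ortho-formylation, in which the magnesium phenoxide of 1 delivers formaldehyde only to one of the two equivalent positions ortho to the oxygen and a second formaldehyde takes up hydride from the benzylic alkoxide to give the salicylaldehyde.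

Step 2
Reactants: 2 2-hydroxy-4,5,6-trimethoxybenzaldehyde
Product: 3 3-bromo-2-hydroxy-4,5,6-trimethoxybenzaldehyde
Conditions: NBS, MeCN, 0 °C to rt
Reagents that add atoms: N-bromosuccinimide (NBS), O=C1CCC(=O)N1Br
Why: Electrophilic aromatic bromination at the only free ring position, which lies ortho to the hydroxy group and to a methoxy group, so no regiochemical question arises.

Step 3
Reactants: 3 3-bromo-2-hydroxy-4,5,6-trimethoxybenzaldehyde
Product: 4 2-hydroxy-3,4,5,6-tetramethoxybenzaldehyde
Conditions: NaOMe, CuCl (20 mol %), DMF/MeOH, 110 °C; then 1 M HCl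
Reagents that add atoms: sodium methoxide, C[O-].[Na+]
Why: Ullmann-type methoxylation of an ortho-bromophenol that bears a formyl group, catalysed by monovalent copper, the reaction type that turns 5-bromovanillin into syringaldehyde; the aldehyde cannot enolize and is deactivated as the vinylogous phenoxide.

Step 4
Reactants: 4 2-hydroxy-3,4,5,6-tetramethoxybenzaldehyde, 5 4-methoxybenzyl chloride (PMBCl)
Product: 6 2,3,4,5-tetramethoxy-6-[(4-methoxybenzyl)oxy]benzaldehyde
Conditions: K2CO3, DMF, 60 °C
Reagents that add atoms: none
Why: Williamson ether synthesis (SN2 of the phenoxide on a reactive benzylic chloride), which brings in C2 and ring B of the target in one piece.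

Step 5
Reactants: 6 2,3,4,5-tetramethoxy-6-[(4-methoxybenzyl)oxy]benzaldehyde, 7 tert-butyl acetate
Product: 9 tert-butyl 3-hydroxy-3-{2,3,4,5-tetramethoxy-6-[(4-methoxybenzyl)oxy]phenyl}propanoate (racemic), via lithium enolate of tert-butyl acetate 8 (not isolated)
Conditions: LiN(iPr)2, THF, −78 °C, 7, then 6; aq NH4Cl
Reagents that add atoms: none
Why: Aldol addition of a preformed ester lithium enolate to a non-enolizable aldehyde; the new carbinol center forms as a racemate and is erased in step 6.

Step 6
Reactants: 9 tert-butyl 3-hydroxy-3-{2,3,4,5-tetramethoxy-6-[(4-methoxybenzyl)oxy]phenyl}propanoate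
Product: 10 tert-butyl 3-oxo-3-{2,3,4,5-tetramethoxy-6-[(4-methoxybenzyl)oxy]phenyl}propanoate
Conditions: Dess–Martin periodinane, CH2Cl2, 0 °C to rt
Reagents that add atoms: none
Why: Dess–Martin oxidation of a secondary benzylic alcohol under nearly neutral conditions, which leaves the PMB ether, the tert-butyl ester and the methoxy groups untouched.

Step 7
Reactants: 10 tert-butyl 3-oxo-3-{2,3,4,5-tetramethoxy-6-[(4-methoxybenzyl)oxy]phenyl}propanoate
Product: 12 tert-butyl (2S,3R)-5,6,7,8-tetramethoxy-2-(4-methoxyphenyl)-4-oxochromane-3-carboxylate, via (E)-aryloxycarbenium ion 11 (not isolated)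
Conditions: Cu(OTf)2 (10 mol %), tBu-box (11 mol %, the enantiomer that gives the 2S product), DDQ (1.2 equiv, added slowly), 4 Å MS, CH2Cl2, −20 to 0 °C
Reagents that add atoms: none
Why: Proposed new method: DDQ takes a hydride from the OCH2 group of the PMB ether of 10, the C–H bond that is activated both by O1 and by ring B with its para 4'-methoxy group, to give the (E)-aryloxycarbenium ion 11, while Cu(OTf)2/tBu-box holds the β-keto ester as a flat six-membered chelate enolate (its proton ends on the reduced quinone), and C3 of this enolate then attacks C2. The closest known reaction type is the enantioselective cross-dehydrogenative cyclization of β-keto esters onto DDQ-generated oxocarbenium ions of benzylic and allylic alkyl ethers under chiral bis(oxazoline)/Cu(OTf)2 catalysis, which gives 2-substituted tetrahydropyran-4-ones, and the DDQ cleavage of phenolic PMB ethers shows that an ion such as 11 is within reach; new here are the phenol-derived ether and the benzo-fused ring. Ring C closes in a 6-(enolendo)-endo-trig mode through a half-chair in which the twist of the aroyl group, enforced by the 5-methoxy group, lifts C3 over the face of the O1=C2 bond. C2 is set by the ligand: the cation is tied to the ketone side of the chelate and can swing only over the enolate face that the neighbouring tert-butyl group of the ligand leaves open, so that, with the enantiomer selected, the Re face of C3 should meet the Si face of C2 (2S). C3 (3R, trans) follows from the (E)-geometry of 11 and the chelate geometry, which place the aryl and ester groups both equatorial, and it is lost in step 8. The step needs hydride abstraction at the PMB methylene rather than oxidation of ring A, of a methoxy group or of product 12, and C- rather than O-attack of the enolate: the para-methoxy group makes this the only strongly hydridic C–H bond, the aroyl group lowers the donor power of ring A, the β-dicarbonyl unit next to C2–H deactivates 12, and an acetal formed by O-attack would re-ionize under the Lewis acid.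

Step 8
Reactants: 12 tert-butyl (2S,3R)-5,6,7,8-tetramethoxy-2-(4-methoxyphenyl)-4-oxochromane-3-carboxylate
Product: 14 (2S)-5,6,7,8,4'-pentamethoxyflavanone, via β-keto acid 13 (not isolated)
Conditions: TsOH·H2O (20 mol %), toluene, 80 °C
Reagents that add atoms: none
Why: Acid-catalysed loss of isobutene from the tert-butyl ester and decarboxylation of β-keto acid 13 through the cyclic six-membered transition state, a known way to free 3-carboxylated flavanones; no base, and hence no enolate that could expel O1 as a phenoxide, is present, so C2 should keep its configuration.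

**Compound list**

1 | 3,4,5-trimethoxyphenol | COc1cc(O)cc(OC)c1OC | starting material
2 | 2-hydroxy-4,5,6-trimethoxybenzaldehyde | COc1cc(O)c(C=O)c(OC)c1OC | intermediate
3 | 3-bromo-2-hydroxy-4,5,6-trimethoxybenzaldehyde | COc1c(Br)c(O)c(C=O)c(OC)c1OC | intermediate
4 | 2-hydroxy-3,4,5,6-tetramethoxybenzaldehyde | COc1c(OC)c(O)c(C=O)c(OC)c1OC | intermediate
5 | 4-methoxybenzyl chloride (PMBCl) | COc1ccc(CCl)cc1 | starting material
6 | 2,3,4,5-tetramethoxy-6-[(4-methoxybenzyl)oxy]benzaldehyde | COc1ccc(COc2c(OC)c(OC)c(OC)c(OC)c2C=O)cc1 | intermediate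
7 | tert-butyl acetate | CC(=O)OC(C)(C)C | starting material
8 | lithium enolate of tert-butyl acetate (not isolated) | [Li+].C=C([O-])OC(C)(C)C | intermediate
9 | tert-butyl 3-hydroxy-3-{2,3,4,5-tetramethoxy-6-[(4-methoxybenzyl)oxy]phenyl}propanoate (racemic) | COc1ccc(COc2c(OC)c(OC)c(OC)c(OC)c2C(O)CC(=O)OC(C)(C)C)cc1 | intermediate
10 | tert-butyl 3-oxo-3-{2,3,4,5-tetramethoxy-6-[(4-methoxybenzyl)oxy]phenyl}propanoate | COc1ccc(COc2c(OC)c(OC)c(OC)c(OC)c2C(=O)CC(=O)OC(C)(C)C)cc1 | intermediate
11 | (E)-aryloxycarbenium ion from 10 by loss of hydride at the PMB methylene (not isolated) | COc1ccc(/C=[O+]/c2c(OC)c(OC)c(OC)c(OC)c2C(=O)CC(=O)OC(C)(C)C)cc1 | intermediate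
12 | tert-butyl (2S,3R)-5,6,7,8-tetramethoxy-2-(4-methoxyphenyl)-4-oxochromane-3-carboxylate (2,3-trans) | COc1ccc([C@@H]2[C@@H](C(=O)OC(C)(C)C)C(=O)c3c(OC)c(OC)c(OC)c(OC)c3O2)cc1 | intermediate
13 | (2S,3R)-5,6,7,8-tetramethoxy-2-(4-methoxyphenyl)-4-oxochromane-3-carboxylic acid (not isolated) | COc1ccc([C@@H]2[C@@H](C(=O)O)C(=O)c3c(OC)c(OC)c(OC)c(OC)c3O2)cc1 | intermediate
14 | (2S)-5,6,7,8,4'-pentamethoxyflavanone | COc1ccc([C@@H]2CC(=O)c3c(OC)c(OC)c(OC)c(OC)c3O2)cc1 | target

**Count and risks**

Total step count: 8. Longest linear sequence: 8 steps (from 1).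

Steps most likely to fail:

1. Step 7 (the labelled step).
- What may go wrong: hydride abstraction from the less donating aryl ether may be sluggish. Electron transfer from ring A may compete. The PMB group may be lost hydrolytically through adventitious water. Closure may occur through the enolate oxygen. Facial selectivity may be poor, or the configuration may erode by Lewis-acid-induced opening and reclosure of ring C.
- Fallback (known chemistry, ring C closed at O1–C2 instead): it sets out from 10. Hydrogenolysis of the PMB ether (H2, Pd/C, EtOAc, rt) would give tert-butyl 3-(2-hydroxy-3,4,5,6-tetramethoxyphenyl)-3-oxopropanoate F1. Knoevenagel condensation with commercial 4-methoxybenzaldehyde (piperidine, AcOH, toluene, 4 Å MS) would give tert-butyl 2-(2-hydroxy-3,4,5,6-tetramethoxybenzoyl)-3-(4-methoxyphenyl)prop-2-enoate F2. An intramolecular oxa-Michael addition follows, catalysed by a cinchona-alkaloid-derived bifunctional thiourea (toluene, −25 °C), with the pseudoenantiomer chosen for the 2S series. This comes back to the route at 12.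

2. Step 8.
- What may go wrong: acid may open ring C through the enol, helped by the 4-methoxyphenyl group at C2, and reclosure would then erode the configuration at C2.
- Fallback (a helper that leaves by hydrogenolysis under neutral conditions): it sets out from 6. Aldol addition of the lithium enolate of benzyl acetate (LiN(iPr)2, THF, −78 °C) would give benzyl 3-hydroxy-3-{2,3,4,5-tetramethoxy-6-[(4-methoxybenzyl)oxy]phenyl}propanoate F3. Dess–Martin oxidation would give benzyl 3-oxo-3-{2,3,4,5-tetramethoxy-6-[(4-methoxybenzyl)oxy]phenyl}propanoate F4. The oxidative closure of step 7 would give benzyl (2S,3R)-5,6,7,8-tetramethoxy-2-(4-methoxyphenyl)-4-oxochromane-3-carboxylate F5. H2, Pd/C in EtOAc at rt frees the acid, so the route is rejoined at 13, which should lose CO2 at or slightly above room temperature to give 14.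

3. Step 3.
- What may go wrong: substitution at the doubly ortho-flanked bromide may be slow, and reductive loss of bromine may compete.
- Fallback (the fifth oxygen comes from a Baeyer–Villiger oxidation, and symmetry solves the final regiochemistry): it sets out from 2. The sequence would run as follows.
 - O-Methylation (MeI, K2CO3, DMF) gives 2,3,4,6-tetramethoxybenzaldehyde F6.
 - mCPBA in CH2Cl2 gives 2,3,4,6-tetramethoxyphenyl formate F7.
 - Methanolysis (K2CO3, MeOH) gives 2,3,4,6-tetramethoxyphenol F8.
 - Methylation gives pentamethoxybenzene F9.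
 - Rieche formylation (Cl2CHOMe, TiCl4, CH2Cl2) gives pentamethoxybenzaldehyde F10.
 - Chelation-controlled removal of one of the two equivalent ortho methyl groups (BCl3, CH2Cl2, −78 to 0 °C) comes back to the route at 4.

**Further compounds**

F1 | step 7 | tert-butyl 3-(2-hydroxy-3,4,5,6-tetramethoxyphenyl)-3-oxopropanoate | COc1c(O)c(C(=O)CC(=O)OC(C)(C)C)c(OC)c(OC)c1OC
F2 | step 7 | tert-butyl 2-(2-hydroxy-3,4,5,6-tetramethoxybenzoyl)-3-(4-methoxyphenyl)prop-2-enoate (alkene geometry not defined) | COc1ccc(C=C(C(=O)OC(C)(C)C)C(=O)c2c(O)c(OC)c(OC)c(OC)c2OC)cc1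
F3 | step 8 | benzyl 3-hydroxy-3-{2,3,4,5-tetramethoxy-6-[(4-methoxybenzyl)oxy]phenyl}propanoate (racemic) | COc1ccc(COc2c(OC)c(OC)c(OC)c(OC)c2C(O)CC(=O)OCc3ccccc3)cc1
F4 | step 8 | benzyl 3-oxo-3-{2,3,4,5-tetramethoxy-6-[(4-methoxybenzyl)oxy]phenyl}propanoate | COc1ccc(COc2c(OC)c(OC)c(OC)c(OC)c2C(=O)CC(=O)OCc3ccccc3)cc1
F5 | step 8 | benzyl (2S,3R)-5,6,7,8-tetramethoxy-2-(4-methoxyphenyl)-4-oxochromane-3-carboxylate | COc1ccc([C@@H]2[C@@H](C(=O)OCc4ccccc4)C(=O)c3c(OC)c(OC)c(OC)c(OC)c3O2)cc1
F6 | step 3 | 2,3,4,6-tetramethoxybenzaldehyde | COc1cc(OC)c(C=O)c(OC)c1OC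
F7 | step 3 | 2,3,4,6-tetramethoxyphenyl formate | COc1cc(OC)c(OC=O)c(OC)c1OC
F8 | step 3 | 2,3,4,6-tetramethoxyphenol | COc1cc(OC)c(O)c(OC)c1OC
F9 | step 3 | pentamethoxybenzene | COc1cc(OC)c(OC)c(OC)c1OC
F10 | step 3 | pentamethoxybenzaldehyde | COc1c(OC)c(OC)c(C=O)c(OC)c1OC
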